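## Structural features

The target is a germacranolide: a ten-membered carbocycle (C1–C10) fused trans across C6–C7 to an α-methylene-γ-butyrolactone (ring oxygen on C6, C12 carbonyl, C11=C13). The carbocycle holds two trisubstituted alkenes, C1=C10 and C4=C5, each carrying a hydroxymethyl group (C14 on C10, C15 on C4). In both alkenes the ring bonds are cis (C9 cis to C2, C3 cis to C6), although the CIP descriptors are E because CH2OH outranks the ring CH2. Three stereocentres stand side by side: C6 (lactone oxygen, allylic to C4=C5), C7 (ring fusion) and C8 (secondary angelate); all are R, C6/C7 trans on the lactone and C7/C8 anti along the chain C6–C9. The fragile groups are the α-methylene lactone (Michael acceptor), the angelate (Z-enoate that isomerises to the tiglate), the allylic C6–O lactone bond (ionisable by low-valent metals), the two primary allylic alcohols, and a free C8 hydroxyl next to the lactone (translactonisation). The real difficulty is closing a medium ring that contains two geometry-defined trisubstituted alkenes without disturbing either geometry or the stereotriad. The key step exploits the fact that C2 and C3 are adjacent methylenes, C2 allylic to C1=C10 and C3 allylic to C4=C5: a sulfone turns C2 into a nucleophile, a bromide keeps C3 an electrophile, and the C2–C3 bond closes the carbocycle onto the finished lactone.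

## Logic of the disconnections

33 back to 30: the C8–O acyl bond and the two O–Si bonds are cut first, because the angelate and the free allylic alcohols are the most labile groups and tolerate no base. This leaves a molecule with three masked hydroxyls. The forward steps need an oxidative benzyl-ether cleavage orthogonal to silyl ethers, an acylation that does not isomerise the Z-enoate, and a non-basic desilylation.

30 back to 27: the C11=C13 bond is cut, so the Michael acceptor is absent from every basic or reductive step before it. The forward step needs clean enolisation at C11, the only acidic position left in 27.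

27 back to 26 and 25 (key disconnection): the C2–S bond and then the ring bond C2–C3 are cut. This opens the ten-membered ring to an acyclic chain that already carries both alkenes, the lactone and all three stereocentres, so the ring closure creates no lasting stereocentre. The forward step demands α-alkylation of the sulfonyl allyl anion, SN2 rather than SN2′ attack at the bromide, and selective deprotonation at C2 in the presence of the lactone.

25 back to 22: the sulfur oxidation level, the C3–Br bond and the C3–C4 bond are cut in turn. The sulfone and the bromide cannot survive hydride or organometallic steps, so they are unveiled last. C3 becomes a one-carbon unit joined to the alkenyl iodide of 22, which demands a coupling with retention of alkene geometry.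

22 back to 20 and 19: the lactone C12–O bond is cut to a 1,4-diol and the C4–I/C5–H pair to an alkyne. The propargylic C6 hydroxyl then serves twice, directing the anti-hydroalumination that fixes the C4=C5 geometry and closing the lactone. The forward steps need primary-selective alcohol oxidation in the presence of a thioether.

19 back to 18, then 17 and 1: the C6–H bond (ketone) and the C5–C6 bond are cut. Lactone 17 is the acylating agent for the acetylide of 1, which gives a convergent union, and the C6 configuration is left to a chiral catalyst. The forward steps need mono-addition to the lactone and reagent control over the α-branched ynone.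

17 back to 14 and 13: the C12–O bond is cut to a vinyl group on C7, and C6 is returned to the alcohol level. A vinyl group is a latent two-carbon hydroxyethyl unit that a hindered borane distinguishes from the trisubstituted alkene by size. An allyl group on C7, as an enolate allylation of a malate would give, was set aside: it has one carbon too many, and its oxidative cleavage would compete with the ring alkenes.

13 back to 12, then 9 and 4: the benzylic C–O bond (the p-methoxybenzyl ether comes from an acetal) and the C9–C10 bond are cut. This gives two fragments of similar size, with the C1=C10 geometry already fixed in 4. The forward step is an sp3–sp2 coupling of a primary triflate with an alkenyl-metal, with retention.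

4 back to 3, 2 and 1: the C–S bond, the C–I/C–H pair and the C2–C1 bond to formaldehyde are cut. The geometry comes from alkoxide-directed anti-hydroalumination of the alkyne.

9 back to 8, 7, 6, 5 and 2: the acetal, the C7–C11 bond (vinyl delivered with inversion to an epoxide), the epoxide C–O bonds and the alkene are cut. C7 and C8 are thereby set by a catalytic asymmetric epoxidation and a stereospecific opening. The forward steps need regioselective attack at C7 rather than C8.

## Other disconnections considered

Alternative 1: The cut is C7–C8. In the forward direction CrCl2 would convert the C13 allylic bromide of the butenolide aldehyde A1 into an allylchromium that attacks the C8 aldehyde through C7, giving A2. In its favour, one step forms the ring, the C7–C8 bond and the exocyclic methylene, so no separate methylenation and no sulfone removal are needed. The 8-epi hydroxyl of A2 could be inverted and acylated at once by a Mitsunobu reaction with angelic acid, arriving at 32. On step economy after the ring closure this plan is better than the chosen one. Against it, two stereocentres (C7 and C8) would be created in the macrocyclisation and controlled only by C6 and the ring-forming transition state. The C8 aldehyde of A1 is β,γ-unsaturated and prone to conjugation, and the Mitsunobu step would act on a hindered carbinol with an acid that isomerises easily. The chosen plan creates no lasting stereocentre in the ring closure and sets C6, C7 and C8 beforehand under reagent control, at the price of a longer endgame.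

Alternative 2: The cut is C5–C6. CrCl2 with catalytic NiCl2 would turn the alkenyl iodide of A3 into an alkenylchromium that adds to the C6 aldehyde, and the alkoxide would lactonise onto the C12 ester to give A4. A4 is the same structure as 27, so this plan reaches that compound without sulfone chemistry and without a dissolving-metal step, which is an advantage over the chosen plan. It equals the chosen plan in closing the ring with both cis alkenes preformed and untouched. Against it, C6 would be created during the macrocyclisation on an α-branched, epimerisable aldehyde, with facial selectivity left to the conformation of the forming ring. The wrong face would give a cis-lactone or none. The iodoalkene terminus of A3 (C5 iodide with C3 and C15 on C4) also needs its own stereocontrolled synthesis, which is less direct than the alkyne hydroalumination used here. The chosen plan fixes C6 by asymmetric transfer hydrogenation before the ring is closed.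

Alternative 3: The cut forms C8–C9 and breaks C1–C6. KH with 18-crown-6 would ionise the tertiary C6 alcohol of the dialkenyl cyclohexenol A5, and the 1,5-diene C8=C7–C6–C1–C10=C9 would rearrange to the ten-membered dienone A6. In its favour, the ring arises by ring expansion with no entropic penalty and no high dilution, which is better than any direct medium-ring closure including the chosen one. The C4=C5 alkene is also cis by construction, and the rearrangement leaves a C6–C7 enolate that could be alkylated to start the lactone. Against it, the C1=C10 geometry and the C8 configuration would both be dictated by the transition state. The usual chair from a trans-dialkenyl substrate gives the trans ring alkene, so the cis alkene would need the cis-dialkenyl isomer A5. A6 also still lacks C11–C13, the C6 stereocentre and the lactone, all of which would have to be installed on a flexible cyclodecadienone open to transannular reactions. The chosen plan is longer before the ring closure but carries every stereocentre and the lactone into it.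

Key step: step 20

Remark: germacranolide numbering is used throughout (C1–C10 ring, C11–C13 lactone carbons, C14 on C10, C15 on C4); the spatial arrangements of the cyclisation substrate 25 and its product 26 were checked against the target and agree at C6, C7, C8 and both alkenes, so neither structure needed correction.

## Steps

Step 1
Reactants: 1 tert-butyldimethyl(prop-2-yn-1-yloxy)silane
Product: 2 4-[(tert-butyldimethylsilyl)oxy]but-2-yn-1-ol
Conditions: n-BuLi, THF, −78 °C; (CH2O)n, −78 °C to rt; aq. NH4Cl
Reagents that add atoms: paraformaldehyde (as formaldehyde), C=O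
Why: Hydroxymethylation of a lithium acetylide with formaldehyde released from the polymer, a standard one-carbon homologation; 2 then feeds both fragment lines (C14/C10/C1/C2 and C9/C8/C7/C6).

Step 2
Reactants: 2 4-[(tert-butyldimethylsilyl)oxy]but-2-yn-1-ol
Product: 3 (Z)-4-[(tert-butyldimethylsilyl)oxy]-3-iodobut-2-en-1-ol
Conditions: NaAlH2(OCH2CH2OMe)2, THF, 0 °C; EtOAc; then I2, THF, −78 °C; aq. Na2S2O3
Reagents that add atoms: iodine, II
Why: Alkoxide-directed anti-hydroalumination of a propargylic alcohol places aluminium on the distal alkyne carbon cis to the carbinol, and iodinolysis proceeds with retention, so iodine (the later site of C9) ends cis to C2 and the CH2OSi group trans to it. Keeping the reduction at 0 °C should avoid elimination of the silyloxy group to an allene.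

Step 3
Reactants: 3 (Z)-4-[(tert-butyldimethylsilyl)oxy]-3-iodobut-2-en-1-ol
Product: 4 tert-butyl{[(Z)-2-iodo-4-(phenylsulfanyl)but-2-en-1-yl]oxy}dimethylsilane
Conditions: PhSSPh, n-Bu3P, THF, rt
Reagents that add atoms: diphenyl disulfide, c1ccccc1SSc1ccccc1
Why: Disulfide–phosphine thioetherification of a primary allylic alcohol (oxyphosphonium formation, then SN2 by thiolate at the unhindered CH2). The thioether is the latent C2 sulfone and, unlike a sulfone, has no acidic proton to interfere with the later hydride and organometallic steps.

Step 4
Reactants: 2 4-[(tert-butyldimethylsilyl)oxy]but-2-yn-1-ol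
Product: 5 (E)-4-[(tert-butyldimethylsilyl)oxy]but-2-en-1-ol
Conditions: NaAlH2(OCH2CH2OMe)2, THF, 0 °C; aq. KNaC4H4O6
Reagents that add atoms: none
Why: The same directed anti-hydroalumination followed by protonolysis is the standard route from a propargylic alcohol to the E allylic alcohol needed for a trans epoxide.

Step 5
Reactants: 5 (E)-4-[(tert-butyldimethylsilyl)oxy]but-2-en-1-ol
Product: 6 [(2R,3R)-3-({[tert-butyl(dimethyl)silyl]oxy}methyl)oxiran-2-yl]methanol
Conditions: Ti(OiPr)4 (cat.), D-(−)-diethyl tartrate (cat.), t-BuOOH, 4 Å molecular sieves, CH2Cl2, −20 °C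
Reagents that add atoms: tert-butyl hydroperoxide, CC(C)(C)OO
Why: Sharpless asymmetric epoxidation of an E allylic alcohol. The D-(−)-tartrate ligand delivers oxygen to the face that gives the (2R,3R) epoxide, which fixes the absolute configuration of the future C8 and, after inversion, of C7.

Step 6
Reactants: 6 [(2R,3R)-3-({[tert-butyl(dimethyl)silyl]oxy}methyl)oxiran-2-yl]methanol
Product: 7 (2S,3S)-4-[(tert-butyldimethylsilyl)oxy]-2-ethenylbutane-1,3-diol
Conditions: CH2=CHMgBr (excess), CuI (cat.), THF/Et2O, −30 to −10 °C; aq. NH4Cl; brief aq. NaIO4 wash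
Reagents that add atoms: vinylmagnesium bromide, C=C[Mg]Br
Why: Copper-catalysed Grignard opening of a 2,3-epoxy alcohol at C2 (the future C7) with inversion gives the anti 2-vinyl-1,3-diol. Attack at the other epoxide carbon is disfavoured by the adjacent electron-withdrawing, bulky CH2OSi group, and any 1,2-diol regioisomer is destroyed by periodate.

Step 7
Reactants: 7 (2S,3S)-4-[(tert-butyldimethylsilyl)oxy]-2-ethenylbutane-1,3-diol
Product: 8 (2S,4S,5S)-4-({[tert-butyl(dimethyl)silyl]oxy}methyl)-5-ethenyl-2-(4-methoxyphenyl)-1,3-dioxane
Conditions: 4-MeOC6H4CH(OMe)2, pyridinium p-toluenesulfonate (cat.), CH2Cl2, rt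
Reagents that add atoms: 4-methoxybenzaldehyde dimethyl acetal, COc1ccc(cc1)C(OC)OC
Why: Acid-catalysed transacetalisation of the only free diol, a 1,3-diol, gives the dioxane with aryl, vinyl and CH2OSi groups all equatorial. The acetal carbon is set under thermodynamic control and is lost again in step 10.

Step 8
Reactants: 8 (2S,4S,5S)-4-({[tert-butyl(dimethyl)silyl]oxy}methyl)-5-ethenyl-2-(4-methoxyphenyl)-1,3-dioxane
Product: 9 [(2S,4S,5S)-5-ethenyl-2-(4-methoxyphenyl)-1,3-dioxan-4-yl]methanol
Conditions: Bu4NF, THF, 0 °C
Reagents that add atoms: none
Why: Fluoride cleavage of the only silyl ether frees the C9 hydroxyl; the acetal is inert to fluoride.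

Step 9
Reactants: 9 [(2S,4S,5S)-5-ethenyl-2-(4-methoxyphenyl)-1,3-dioxan-4-yl]methanol; 4 tert-butyl{[(Z)-2-iodo-4-(phenylsulfanyl)but-2-en-1-yl]oxy}dimethylsilane
Product: 12 (2S,4R,5S)-4-[(E)-2-({[tert-butyl(dimethyl)silyl]oxy}methyl)-4-(phenylsulfanyl)but-2-en-1-yl]-5-ethenyl-2-(4-methoxyphenyl)-1,3-dioxane (C9 cis to C2), via primary triflate 10 (not isolated), via alkenylmagnesium chloride 11 (not isolated)
Conditions: 9: Tf2O, 2,6-lutidine, CH2Cl2, −78 °C, cold aqueous wash; 4: i-PrMgCl·LiCl, THF, −30 °C; then 10 added to 11, CuBr·SMe2 (cat.), THF, −78 to −20 °C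
Reagents that add atoms: none
Why: Iodine–magnesium exchange of an alkenyl iodide proceeds with retention, and copper-catalysed cross-coupling of the alkenyl Grignard reagent with a primary alkyl triflate forms C9–C10 with retention, so the C1=C10 geometry set in step 2 is carried over. A triflate next to an acetal carbon is a well-behaved electrophile of this kind, and the cold magnesium reagent is less prone than the lithium one to lose silanolate or to abstract the thioallylic proton.

Step 10
Reactants: 12 the coupled dioxane
Product: 13 (2S,3R,5E)-5-({[tert-butyl(dimethyl)silyl]oxy}methyl)-2-ethenyl-3-[(4-methoxyphenyl)methoxy]-7-(phenylsulfanyl)hept-5-en-1-ol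
Conditions: i-Bu2AlH, CH2Cl2, −78 to 0 °C; aq. KNaC4H4O6
Reagents that add atoms: none
Why: Regioselective reductive opening of a p-methoxybenzylidene acetal: aluminium coordinates the less hindered primary oxygen, that C–O bond breaks, and hydride reduces the oxocarbenium ion, leaving the p-methoxybenzyl ether on the secondary C8 oxygen and the C6 alcohol free.

Step 11
Reactants: 13 the C6 primary alcohol
Product: 14 (2R,3R,5E)-5-({[tert-butyl(dimethyl)silyl]oxy}methyl)-2-ethenyl-3-[(4-methoxyphenyl)methoxy]-7-(phenylsulfanyl)hept-5-enoic acid
Conditions: TEMPO (cat.), PhI(OAc)2, MeCN/aq. pH 7 buffer, rt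
Reagents that add atoms: water, O
Why: Oxoammonium-mediated oxidation of a primary alcohol through the aldehyde hydrate to the acid under near-neutral conditions; these conditions spare aryl thioethers (as in thioglycoside oxidations) and should not move the β,γ-alkene into conjugation. The acid level at C6 is what later lets a lactone serve as acylating agent.

Step 12
Reactants: 14 the α-vinyl carboxylic acid
Product: 17 (3R)-3-[(1R,3E)-3-({[tert-butyl(dimethyl)silyl]oxy}methyl)-1-[(4-methoxyphenyl)methoxy]-5-(phenylsulfanyl)pent-3-en-1-yl]oxolan-2-one (C7 and C8 as in the target), via borane adduct 15 (not isolated), via hydroxy acid 16 (not isolated)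
Conditions: 9-BBN-H (excess), THF, 0 °C to rt; NaBO3·4H2O, H2O, rt; then aq. citric acid, rt
Reagents that add atoms: sodium perborate, [Na+].[O-]OB=O
Why: Hydroboration–oxidation: 9-BBN-H reacts with the monosubstituted vinyl group far faster than with the hindered trisubstituted alkene and places boron on the terminal carbon C12, while the acid is held as an acyloxyborane and is not reduced. Perborate oxidises the C–B bond without touching the thioether, and the γ-hydroxy acid lactonises on acidification.

Step 13
Reactants: 17 the C6-carbonyl lactone; 1 tert-butyldimethyl(prop-2-yn-1-yloxy)silane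
Product: 18 hydroxy ynone: C6 ketone flanked by the C5≡C4–CH2OSi alkyne, with free C12 hydroxyl and C7, C8 unchanged
Conditions: 1, n-BuLi, THF, −78 °C; then 17, −78 °C; aq. NH4Cl at −78 °C
Reagents that add atoms: none
Why: Addition of a lithium acetylide to a γ-lactone stops at the lithium hemiketal, which opens on work-up to the ω-hydroxy ynone. The cold quench limits epimerisation at C7 and β-elimination of the C8 ether.

Step 14
Reactants: 18 the hydroxy ynone
Product: 19 (6S)-propargylic diol (C6 and C12 hydroxyls; C7, C8 unchanged)
Conditions: RuCl[(S,S)-TsDPEN](p-cymene) (cat., amido form, no added base), i-PrOH, rt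
Reagents that add atoms: none
Why: Noyori asymmetric transfer hydrogenation of an alkynyl ketone: the (S,S) catalyst delivers hydride to the face that gives the (S)-propargylic alcohol, with the alkyne taking the role the arene plays in aryl ketones. C6 is thus set by the catalyst and not by the adjacent C7 centre, and base-free conditions protect the α-stereocentre.

Step 15
Reactants: 19 the propargylic diol
Product: 20 (Z)-alkenyl iodide diol (iodine on C4, cis to C6)
Conditions: NaAlH2(OCH2CH2OMe)2, THF, 0 °C; EtOAc; then I2, THF, −78 °C; aq. Na2S2O3
Reagents that add atoms: iodine, II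
Why: The same alkoxide-directed anti-hydroalumination/iodination as in step 2, now directed by the C6 alkoxide: hydrogen goes to C5 and iodine to C4 cis to C6, which is the position C3 must occupy. The thioether, the benzyl ether and the silyl ethers are inert to the hydride.

Step 16
Reactants: 20 the alkenyl iodide diol
Product: 22 trans-lactone (C12 carbonyl, O on C6) carrying the C4 alkenyl iodide, via lactol 21 (not isolated)
Conditions: TEMPO (cat.), PhI(OAc)2, CH2Cl2, rt
Reagents that add atoms: none
Why: Oxidative lactonisation of a 1,4-diol: the oxoammonium salt oxidises the unhindered primary C12 alcohol first, the aldehyde is trapped by the C6 hydroxyl as the five-membered lactol, and the lactol is oxidised to the lactone. The trans relationship on the lactone follows from the C6 and C7 centres already in place.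

Step 17
Reactants: 22 the iodo lactone
Product: 23 C3 allylic alcohol (CH2OH on C4, cis to C6)
Conditions: Bu3SnCH2OH, Pd(PPh3)4 (cat.), 1,4-dioxane, 80 °C
Reagents that add atoms: (tributylstannyl)methanol, CCCC[Sn](CCCC)(CCCC)CO
Why: Migita–Kosugi–Stille coupling of an alkenyl iodide with a hydroxymethylstannane installs C3 with retention of alkene geometry and needs no reducing agent, so the lactone is not at risk from hydride. Oxidative addition into the C–I bond is much faster than ionisation of the allylic lactone, and the sulfur is still a thioether at this stage.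

Step 18
Reactants: 23 the C3 allylic alcohol
Product: 24 C3 allylic bromide (C2 still a phenyl thioether)
Conditions: CBr4, PPh3, 2,6-lutidine, CH2Cl2, 0 °C
Reagents that add atoms: carbon tetrabromide, BrC(Br)(Br)Br
Why: Appel bromination of a primary allylic alcohol by SN2 displacement of the oxyphosphonium group; the conditions are neutral and leave the lactone, thioether and ethers alone.

Step 19
Reactants: 24 the bromo thioether
Product: 25 cyclisation substrate: trans-lactone with C2 allylic phenyl sulfone and C3 allylic bromide
Conditions: mCPBA (2.2 equiv), NaHCO3, CH2Cl2, −20 to 0 °C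
Reagents that add atoms: 3-chloroperoxybenzoic acid, OOC(=O)c1cccc(Cl)c1
Why: Peracid oxidation of the thioether through the sulfoxide to the sulfone is much faster than epoxidation of the two trisubstituted alkenes, which are each deactivated by allylic oxygen, bromine or sulfur substituents. Doing this last means the acidic sulfone never meets a hydride, an organometallic reagent or zerovalent palladium.

Step 20
Reactants: 25 the sulfone bromide
Product: 26 ten-membered carbocycle with phenylsulfonyl on C2 (either C2 epimer)
Conditions: KN(SiMe3)2 (1.0 equiv, added slowly), THF, −78 °C, ca. 0.002 M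
Reagents that add atoms: none
Why: KN(SiMe3)2 removes one C2 proton, which is allylic and α to the sulfone and therefore several pKa units more acidic than the C11 lactone protons. The potassium sulfonyl-allyl anion then displaces bromide from the primary allylic C3 in an intramolecular SN2 reaction, a 10-exo-tet closure that forms C2–C3 and the carbocycle. The closest known reaction type is the intramolecular alkylation of sulfone- or sulfide-stabilised allylic carbanions by allylic halides, used to close ten- to fourteen-membered 1,5-diene rings. No allyl-metal or π-allyl species is formed at either alkene and the anion reacts at its α-carbon, so both preformed cis ring geometries should be retained. The only new stereocentre is C2, which is lost in step 21; C6, C7 and C8 are not touched. The step needs α- over γ-alkylation (favoured by the sulfone, and γ-attack at the fully substituted C10 would give an eight-membered ring), SN2 over SN2′ (C5 is hindered and would also give an eight-membered ring), and the sulfonyl carbanion rather than the lactone enolate (secured by the acidity gap and by adding one equivalent of base slowly to dilute 25, so that excess base never meets the lactone). The trans-lactone and the two cis alkenes fold the chain so that C2 and C3 can meet, and high dilution suppresses dimerisation.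

Step 21
Reactants: 26 the macrocyclic sulfone
Product: 27 trans-fused lactone macrocycle with C2 as CH2 and C8 as its p-methoxybenzyl ether
Conditions: Na(Hg), Na2HPO4, MeOH/THF, −20 °C
Reagents that add atoms: none
Why: Buffered sodium amalgam desulfonylation: electron transfer cleaves the C2–S bond and the allyl anion is protonated at the less substituted terminus C2, which keeps the trisubstituted C1=C10 alkene. The phosphate buffer keeps methoxide away from the lactone.

Step 22
Reactants: 27 the saturated lactone macrocycle
Product: 30 α-methylene lactone macrocycle (C11=C13), via Mannich base 28 (not isolated), via ammonium iodide 29 (not isolated)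
Conditions: LiN(i-Pr)2, THF, −78 °C; CH2=NMe2+ I−, −78 °C to rt; MeI, MeOH, rt; aq. NaHCO3, CH2Cl2
Reagents that add atoms: N,N-dimethylmethyleneiminium iodide, C=[N+](C)C.[I-]
Why: Lactone α-methylenation by enolate aminomethylation with Eschenmoser's salt, quaternisation and Hofmann-type elimination. C11 is the only acidic position left, and the mild final elimination avoids the strong base that the exocyclic enoate would not tolerate.

Step 23
Reactants: 30 the C8 p-methoxybenzyl ether
Product: 31 C8 alcohol (bis-silyl α-methylene lactone)
Conditions: DDQ, CH2Cl2/aq. pH 7 buffer, 0 °C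
Reagents that add atoms: none
Why: Oxidative cleavage of the electron-rich benzyl ether by hydride abstraction and hydrolysis of the oxocarbenium ion. Silyl ethers, the 1,5-diene and the enoate are not oxidised under buffered conditions, and the neutral pH guards against translactonisation to the C8 oxygen.

Step 24
Reactants: 31 the C8 alcohol
Product: 32 C8 angelate (bis-silyl ether of the target)
Conditions: angelic acid, 2,4,6-Cl3C6H2COCl, Et3N, toluene, rt; then 31, 80 °C
Reagents that add atoms: angelic acid [(Z)-2-methylbut-2-enoic acid], C/C=C(/C)C(=O)O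
Why: Yamaguchi-type esterification through the preformed mixed anhydride, run without a nucleophilic amine catalyst, acylates hindered secondary alcohols while keeping the Z geometry of the angeloyl group; nucleophilic catalysts promote isomerisation to the tiglate by reversible conjugate addition.

Step 25
Reactants: 32 the bis-silyl ether
Product: 33 target, (6R,7R,8R)-8-angeloyloxy-14,15-dihydroxygermacra-1(10),4,11(13)-trien-12,6-olide (ring alkenes cis along the ring)
Conditions: HF·pyridine, pyridine, THF, 0 °C to rt
Reagents that add atoms: none
Why: Buffered fluoride cleavage of the two primary allylic silyl ethers under weakly acidic, non-nucleophilic conditions that leave the α-methylene lactone and the angelate intact; no stereocentre or alkene is involved.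

## Compound list

1 | tert-butyldimethyl(prop-2-yn-1-yloxy)silane | C#CCO[Si](C)(C)C(C)(C)C | starting material
2 | 4-[(tert-butyldimethylsilyl)oxy]but-2-yn-1-ol | OCC#CCO[Si](C)(C)C(C)(C)C | intermediate
3 | (Z)-4-[(tert-butyldimethylsilyl)oxy]-3-iodobut-2-en-1-ol | OC/C=C(\I)CO[Si](C)(C)C(C)(C)C | intermediate
4 | tert-butyl{[(Z)-2-iodo-4-(phenylsulfanyl)but-2-en-1-yl]oxy}dimethylsilane | c1ccccc1SC/C=C(\I)CO[Si](C)(C)C(C)(C)C | intermediate
5 | (E)-4-[(tert-butyldimethylsilyl)oxy]but-2-en-1-ol | OC/C=C/CO[Si](C)(C)C(C)(C)C | intermediate
6 | [(2R,3R)-3-({[tert-butyl(dimethyl)silyl]oxy}methyl)oxiran-2-yl]methanol | OC[C@H]1O[C@@H]1CO[Si](C)(C)C(C)(C)C | intermediate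
7 | (2S,3S)-4-[(tert-butyldimethylsilyl)oxy]-2-ethenylbutane-1,3-diol | OC[C@H](C=C)[C@H](O)CO[Si](C)(C)C(C)(C)C | intermediate
8 | (2S,4S,5S)-4-({[tert-butyl(dimethyl)silyl]oxy}methyl)-5-ethenyl-2-(4-methoxyphenyl)-1,3-dioxane | COc1ccc(cc1)[C@H]1OC[C@H](C=C)[C@@H](CO[Si](C)(C)C(C)(C)C)O1 | intermediate
9 | [(2S,4S,5S)-5-ethenyl-2-(4-methoxyphenyl)-1,3-dioxan-4-yl]methanol | COc1ccc(cc1)[C@H]1OC[C@H](C=C)[C@@H](CO)O1 | intermediate
10 | [(2S,4S,5S)-5-ethenyl-2-(4-methoxyphenyl)-1,3-dioxan-4-yl]methyl trifluoromethanesulfonate | COc1ccc(cc1)[C@H]1OC[C@H](C=C)[C@@H](COS(=O)(=O)C(F)(F)F)O1 | intermediate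
11 | {(Z)-1-({[tert-butyl(dimethyl)silyl]oxy}methyl)-3-(phenylsulfanyl)prop-1-en-1-yl}magnesium chloride (LiCl complex) | c1ccccc1SC/C=C(\[Mg]Cl)CO[Si](C)(C)C(C)(C)C | intermediate
12 | (2S,4R,5S)-4-[(E)-2-({[tert-butyl(dimethyl)silyl]oxy}methyl)-4-(phenylsulfanyl)but-2-en-1-yl]-5-ethenyl-2-(4-methoxyphenyl)-1,3-dioxane | COc1ccc(cc1)[C@H]1OC[C@H](C=C)[C@@H](C/C(CO[Si](C)(C)C(C)(C)C)=C\CSc2ccccc2)O1 | intermediate
13 | (2S,3R,5E)-5-({[tert-butyl(dimethyl)silyl]oxy}methyl)-2-ethenyl-3-[(4-methoxyphenyl)methoxy]-7-(phenylsulfanyl)hept-5-en-1-ol | OC[C@H](C=C)[C@H](OCc1ccc(OC)cc1)C/C(CO[Si](C)(C)C(C)(C)C)=C\CSc1ccccc1 | intermediate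
14 | (2R,3R,5E)-5-({[tert-butyl(dimethyl)silyl]oxy}methyl)-2-ethenyl-3-[(4-methoxyphenyl)methoxy]-7-(phenylsulfanyl)hept-5-enoic acid | OC(=O)[C@H](C=C)[C@H](OCc1ccc(OC)cc1)C/C(CO[Si](C)(C)C(C)(C)C)=C\CSc1ccccc1 | intermediate
15 | borane adduct of 14: 9-borabicyclo[3.3.1]nonan-9-yl on C12, acid held as its 9-BBN acyloxyborane | O=C(OB1C2CCCC1CCC2)[C@H](CCB1C2CCCC1CCC2)[C@H](OCc1ccc(OC)cc1)C/C(CO[Si](C)(C)C(C)(C)C)=C\CSc1ccccc1 | intermediate
16 | hydroxy acid: 2-(2-hydroxyethyl) analogue of 14 (C12 hydroxyl, C6 acid) | OC(=O)[C@H](CCO)[C@H](OCc1ccc(OC)cc1)C/C(CO[Si](C)(C)C(C)(C)C)=C\CSc1ccccc1 | intermediate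
17 | (3R)-3-[(1R,3E)-3-({[tert-butyl(dimethyl)silyl]oxy}methyl)-1-[(4-methoxyphenyl)methoxy]-5-(phenylsulfanyl)pent-3-en-1-yl]oxolan-2-one (C6 carbonyl, ring O on C12) | O=C1OCC[C@@H]1[C@H](OCc2ccc(OC)cc2)C/C(CO[Si](C)(C)C(C)(C)C)=C\CSc2ccccc2 | intermediate
18 | hydroxy ynone: C6 ketone, C5≡C4–C15H2OSi alkyne, free C12 hydroxyl, C7 and C8 as in the target | OCC[C@@H](C(=O)C#CCO[Si](C)(C)C(C)(C)C)[C@H](OCc1ccc(OC)cc1)C/C(CO[Si](C)(C)C(C)(C)C)=C\CSc1ccccc1 | intermediate
19 | (6S)-propargylic diol (C6 and C12 hydroxyls), C7 and C8 as in the target | OCC[C@@H]([C@H](O)C#CCO[Si](C)(C)C(C)(C)C)[C@H](OCc1ccc(OC)cc1)C/C(CO[Si](C)(C)C(C)(C)C)=C\CSc1ccccc1 | intermediate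
20 | alkenyl iodide diol: (Z)-C5=C4 with iodine on C4 cis to C6, C6 and C12 hydroxyls | OCC[C@@H]([C@H](O)/C=C(\I)CO[Si](C)(C)C(C)(C)C)[C@H](OCc1ccc(OC)cc1)C/C(CO[Si](C)(C)C(C)(C)C)=C\CSc1ccccc1 | intermediate
21 | lactol of 22 (C12 hemiacetal, both anomers) | C1C(O)O[C@H](/C=C(\I)CO[Si](C)(C)C(C)(C)C)[C@H]1[C@H](OCc2ccc(OC)cc2)C/C(CO[Si](C)(C)C(C)(C)C)=C\CSc2ccccc2 | intermediate
22 | trans-4,5-disubstituted γ-lactone (12,6-olide) with C4 alkenyl iodide, C8 p-methoxybenzyl ether and C2 phenyl thioether | C1C(=O)O[C@H](/C=C(\I)CO[Si](C)(C)C(C)(C)C)[C@H]1[C@H](OCc2ccc(OC)cc2)C/C(CO[Si](C)(C)C(C)(C)C)=C\CSc2ccccc2 | intermediate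
23 | C3 allylic alcohol of the lactone (C3H2OH on C4, cis to C6) | C1C(=O)O[C@H](/C=C(/CO[Si](C)(C)C(C)(C)C)CO)[C@H]1[C@H](OCc2ccc(OC)cc2)C/C(CO[Si](C)(C)C(C)(C)C)=C\CSc2ccccc2 | intermediate
24 | C3 allylic bromide with C2 phenyl thioether | C1C(=O)O[C@H](/C=C(/CO[Si](C)(C)C(C)(C)C)CBr)[C@H]1[C@H](OCc2ccc(OC)cc2)C/C(CO[Si](C)(C)C(C)(C)C)=C\CSc2ccccc2 | intermediate
25 | cyclisation substrate: lactone with C2 allylic phenyl sulfone and C3 allylic bromide | C1C(=O)O[C@H](/C=C(/CO[Si](C)(C)C(C)(C)C)CBr)[C@H]1[C@H](OCc2ccc(OC)cc2)C/C(CO[Si](C)(C)C(C)(C)C)=C\CS(=O)(=O)c2ccccc2 | intermediate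
26 | lactone macrocycle with phenylsulfonyl on C2 (C2 epimers) | C1C(=O)O[C@@H]2/C=C(/CO[Si](C)(C)C(C)(C)C)CC(S(=O)(=O)c3ccccc3)/C=C(/CO[Si](C)(C)C(C)(C)C)C[C@@H](OCc3ccc(OC)cc3)[C@@H]12 | intermediate
27 | desulfonylated trans-fused lactone macrocycle, C8 p-methoxybenzyl ether | C1C(=O)O[C@@H]2/C=C(/CO[Si](C)(C)C(C)(C)C)CC/C=C(/CO[Si](C)(C)C(C)(C)C)C[C@@H](OCc3ccc(OC)cc3)[C@@H]12 | intermediate
28 | C11 (dimethylamino)methyl lactone (Mannich base, C11 undefined) | CN(C)CC1C(=O)O[C@@H]2/C=C(/CO[Si](C)(C)C(C)(C)C)CC/C=C(/CO[Si](C)(C)C(C)(C)C)C[C@@H](OCc3ccc(OC)cc3)[C@@H]12 | intermediate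
29 | C11 (trimethylammonio)methyl lactone iodide | C[N+](C)(C)CC1C(=O)O[C@@H]2/C=C(/CO[Si](C)(C)C(C)(C)C)CC/C=C(/CO[Si](C)(C)C(C)(C)C)C[C@@H](OCc3ccc(OC)cc3)[C@@H]12.[I-] | intermediate
30 | α-methylene lactone macrocycle, C8 p-methoxybenzyl ether, C14 and C15 silyl ethers | C=C1C(=O)O[C@@H]2/C=C(/CO[Si](C)(C)C(C)(C)C)CC/C=C(/CO[Si](C)(C)C(C)(C)C)C[C@@H](OCc3ccc(OC)cc3)[C@@H]12 | intermediate
31 | α-methylene lactone macrocycle with free (8R) hydroxyl | C=C1C(=O)O[C@@H]2/C=C(/CO[Si](C)(C)C(C)(C)C)CC/C=C(/CO[Si](C)(C)C(C)(C)C)C[C@@H](O)[C@@H]12 | intermediate
32 | C8 angelate, C14 and C15 silyl ethers | C=C1C(=O)O[C@@H]2/C=C(/CO[Si](C)(C)C(C)(C)C)CC/C=C(/CO[Si](C)(C)C(C)(C)C)C[C@@H](OC(=O)/C(C)=C\C)[C@@H]12 | intermediate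
33 | (6R,7R,8R)-8-angeloyloxy-14,15-dihydroxygermacra-1(10),4,11(13)-trien-12,6-olide (CNP0182172.4) | C=C1C(=O)O[C@@H]2/C=C(/CO)CC/C=C(/CO)C[C@@H](OC(=O)/C(C)=C\C)[C@@H]12 | target

## Step count and least certain steps

Total: 25 steps. Longest linear sequence: 23 steps (step 1, then steps 4 to 25); steps 2 and 3 form the branch that delivers 4.

Step 20 (key step). Ring closure may be outpaced by intermolecular alkylation, since a ten-membered ring is entropically and transannularly costly. Proton transfer may also generate the lactone enolate, whose C11 can reach C3 through a six-membered transition state, and the allylic bromide may be lost to base. The fallback removes the competing acidic site. It sets out from 25, which is reduced with i-Bu2AlH at −78 °C to the lactol F1; the anomeric hydroxyl is silylated with Et3SiOTf and 2,6-lutidine to give the triethylsilyl lactol ether F2; KN(SiMe3)2 under the same dilution then closes the ring to the macrocyclic silyl lactol F3. Buffered HF·pyridine would cleave the anomeric silyl ether selectively, and TEMPO with PhI(OAc)2 would oxidise the lactol, returning to the route at 26.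

Step 9. The alkenylmagnesium reagent may form slowly, eliminate silanolate towards an allene, or move its charge to the thioallylic carbon by proton transfer, and the triflate may decompose before it is captured. The fallback replaces the organometallic coupling by carbanion alkylation and olefination. From triflate 10, the sodium salt of triethyl phosphonoacetate (NaH, THF/DMF) would give the alkylated phosphonate F4. A Horner–Wadsworth–Emmons reaction with (phenylsulfanyl)acetaldehyde would give the enoate F5, whose normal geometry (ester trans to C2) is the one required. Reduction with i-Bu2AlH at −78 °C, with the acetal intact, would give the allylic alcohol F6, and silylation with t-BuMe2SiCl and imidazole returns to the route at 12.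

Step 6. The vinyl nucleophile may attack the epoxide at C8 as well as at C7, which lowers the throughput of the stereodefining step. The fallback removes the regiochemical question by symmetry. From 6, Bu4NF would give the C2-symmetric epoxy diol F7, whose two epoxide carbons are equivalent, so copper-catalysed addition of CH2=CHMgBr at low temperature can give only the triol F8. Thermodynamic acetalisation with 4-methoxybenzaldehyde dimethyl acetal, which favours the all-equatorial 1,3-dioxane, returns to the route at 9.

Step 17. Transfer of the hydroxymethyl group from tin may be slow at the temperature required, and during that time zerovalent palladium may ionise the allylic lactone (epimerisation at C6) or the iodide may be reduced. The fallback introduces C3 at the aldehyde oxidation level under milder conditions. From 22, carbonylative formylation (Pd(PPh3)4, CO, Bu3SnH, THF, 50 °C) would give the enal F9, and Luche reduction (NaBH4, CeCl3, MeOH, −40 °C), which spares the lactone, returns to the route at 23.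

Step 21. The allyl anion formed on C–S cleavage may be protonated at C10, moving the C1=C10 alkene, and the allylic lactone C–O bond may suffer reduction or methanolysis. The fallback replaces electron transfer by hydride delivery. From 26, Pd(PPh3)4-catalysed displacement of the sulfinate with NaBH4 (THF/i-PrOH, 0 °C) would place hydride at the less substituted C2 terminus of the π-allyl intermediate and return to the route at 27; it makes no new compound.

## Further compounds

F1 | step 20 | lactol of 25 (C12 hemiacetal) with C2 sulfone and C3 bromide | C1C(O)O[C@H](/C=C(/CO[Si](C)(C)C(C)(C)C)CBr)[C@H]1[C@H](OCc2ccc(OC)cc2)C/C(CO[Si](C)(C)C(C)(C)C)=C\CS(=O)(=O)c2ccccc2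
F2 | step 20 | triethylsilyl lactol ether of F1 | C1C(O[Si](CC)(CC)CC)O[C@H](/C=C(/CO[Si](C)(C)C(C)(C)C)CBr)[C@H]1[C@H](OCc2ccc(OC)cc2)C/C(CO[Si](C)(C)C(C)(C)C)=C\CS(=O)(=O)c2ccccc2
F3 | step 20 | macrocyclic C2 sulfone with the lactone masked as its triethylsilyl lactol ether | C1C(O[Si](CC)(CC)CC)O[C@@H]2/C=C(/CO[Si](C)(C)C(C)(C)C)CC(S(=O)(=O)c3ccccc3)/C=C(/CO[Si](C)(C)C(C)(C)C)C[C@@H](OCc3ccc(OC)cc3)[C@@H]12
F4 | step 9 | ethyl 2-(diethoxyphosphoryl)-3-[(2S,4R,5S)-5-ethenyl-2-(4-methoxyphenyl)-1,3-dioxan-4-yl]propanoate | COc1ccc(cc1)[C@H]1OC[C@H](C=C)[C@@H](CC(C(=O)OCC)P(=O)(OCC)OCC)O1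
F5 | step 9 | ethyl (E)-2-{[(2S,4R,5S)-5-ethenyl-2-(4-methoxyphenyl)-1,3-dioxan-4-yl]methyl}-4-(phenylsulfanyl)but-2-enoate | COc1ccc(cc1)[C@H]1OC[C@H](C=C)[C@@H](C/C(C(=O)OCC)=C\CSc2ccccc2)O1
F6 | step 9 | C14 allylic alcohol corresponding to 12 (silyl group absent) | COc1ccc(cc1)[C@H]1OC[C@H](C=C)[C@@H](C/C(CO)=C\CSc2ccccc2)O1
F7 | step 6 | [(2R,3R)-oxirane-2,3-diyl]dimethanol | OC[C@H]1O[C@@H]1CO
F8 | step 6 | (2S,3S)-3-ethenylbutane-1,2,4-triol | OC[C@H](C=C)[C@H](O)CO
F9 | step 17 | C3 enal of the lactone (CHO on C4, cis to C6) | C1C(=O)O[C@H](/C=C(/CO[Si](C)(C)C(C)(C)C)C=O)[C@H]1[C@H](OCc2ccc(OC)cc2)C/C(CO[Si](C)(C)C(C)(C)C)=C\CSc2ccccc2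
F0 | step 21 | none | none
A1 | alternative 1 | 3-(bromomethyl)butenolide carrying the C5–C10 chain with a C8 aldehyde | O=C1O[C@H](/C=C(/CO[Si](C)(C)C(C)(C)C)CC/C=C(/CO[Si](C)(C)C(C)(C)C)CC=O)C=C1CBr
A2 | alternative 1 | bis-silyl α-methylene lactone macrocycle with free 8-epi hydroxyl | C=C1C(=O)O[C@@H]2/C=C(/CO[Si](C)(C)C(C)(C)C)CC/C=C(/CO[Si](C)(C)C(C)(C)C)C[C@H](O)[C@@H]12
A3 | alternative 2 | methyl ester aldehyde with C5 alkenyl iodide (C6 aldehyde, C12 ester, C8 p-methoxybenzyl ether) | COC(=O)C[C@@H](C=O)[C@H](OCc1ccc(OC)cc1)C/C(CO[Si](C)(C)C(C)(C)C)=C\CC/C(CO[Si](C)(C)C(C)(C)C)=C\I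
A4 | alternative 2 | trans-fused lactone macrocycle lacking the exo-methylene (same structure as 27) | C1C(=O)O[C@@H]2/C=C(/CO[Si](C)(C)C(C)(C)C)CC/C=C(/CO[Si](C)(C)C(C)(C)C)C[C@@H](OCc3ccc(OC)cc3)[C@@H]12
A5 | alternative 3 | cis-1,2-dialkenyl cyclohex-3-enol drawn as one enantiomer with an (E)-enol ether (C6 tertiary alcohol, C1 isopropenyl-type substituent) | O[C@]1(/C=C/OCc2ccc(OC)cc2)C=C(CO[Si](C)(C)C(C)(C)C)CC[C@H]1C(=C)CO[Si](C)(C)C(C)(C)C
A6 | alternative 3 | ten-membered dienone with C6 ketone and C8 p-methoxybenzyl ether | O=C1/C=C(/CO[Si](C)(C)C(C)(C)C)CC/C=C(/CO[Si](C)(C)C(C)(C)C)C[C@@H](OCc2ccc(OC)cc2)C1
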